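**Retrosynthetic overview**

1. Target 17 ⇐ bis-silyl flavanone 16 (both aryl silyl ethers removed last).
2. 16 ⇐ ynone 14: rings C and A close in one operation. The alkynone is tethered through O1–C2–C3–C4 to a 1-alkoxy-3-silyloxycyclohexa-1,3-diene; intramolecular Diels–Alder reaction, then loss of ethene (Alder–Rickert), leaves the resorcinol-type ring A.
3. 14 ⇐ Weinreb amide 12 + HC≡CMgBr; 12 ⇐ (S)-alcohol 9 + 3-chlorocyclohexenone 10 (vinylic substitution, then α′-silylation).
4. 9 ⇐ β-keto amide 8 by asymmetric transfer hydrogenation (sets C2); 8 ⇐ ring B ester 6 + acetamide 7.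
5. 6 ⇐ methyl 5-bromovanillate 1 (methyl moved from O5 to O4, silylation, Stille prenylation). Ring order: ring B is bought; rings C and A are formed together.

Assumption: 1, 5, 7, 10 and 13 are bought (1 is otherwise one bromination from methyl vanillate, 10 one step from cyclohexane-1,3-dione); "Ar" in names means 4-methoxy-3-(3-methylbut-2-en-1-yl)-5-[(triisopropylsilyl)oxy]phenyl.

**Route**

Step 1
Reactants: 1 methyl 3-bromo-4-hydroxy-5-methoxybenzoate
Product: 2 methyl 3-bromo-4,5-dihydroxybenzoate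
Conditions: AlCl3 (1.2 equiv), pyridine (4.5 equiv), CH2Cl2, reflux; aq HCl
Reagents that add atoms: none
Why: Chelation-directed aryl methyl ether cleavage (Lewis acid-assisted SN2 demethylation by pyridine) removes only the methoxy group next to the free phenol and leaves the methyl ester alone.

Step 2
Reactants: 2 methyl 3-bromo-4,5-dihydroxybenzoate
Product: 3 methyl 3-bromo-5-hydroxy-4-methoxybenzoate
Conditions: MeI (1.05 equiv), Li2CO3 (1.1 equiv), DMF, 40 °C
Reagents that add atoms: iodomethane, CI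
Why: Williamson etherification under a weak base, which ionises only the more acidic 4-OH (para to the ester, ortho to bromine), so mono-methylation occurs there.

Step 3
Reactants: 3 methyl 3-bromo-5-hydroxy-4-methoxybenzoate
Product: 4 methyl 3-bromo-4-methoxy-5-[(triisopropylsilyl)oxy]benzoate
Conditions: iPr3SiCl, imidazole, DMF, rt
Reagents that add atoms: chlorotriisopropylsilane, CC(C)[Si](Cl)(C(C)C)C(C)C
Why: Standard phenol silylation; the bulky triisopropylsilyl ether resists alkoxides, amide enolates and Grignard reagents and does not migrate.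

Step 4
Reactants: 4 methyl 3-bromo-4-methoxy-5-[(triisopropylsilyl)oxy]benzoate; 5 tributyl(3-methylbut-2-en-1-yl)stannane
Product: 6 methyl 4-methoxy-3-(3-methylbut-2-en-1-yl)-5-[(triisopropylsilyl)oxy]benzoate
Conditions: Pd(PPh3)4 (5 mol %), DMF, 100 °C
Reagents that add atoms: none
Why: Stille cross-coupling, in which reductive elimination from the prenylpalladium intermediate at its unsubstituted terminus gives the linear prenyl arene while ester and silyl ether are inert.

Step 5
Reactants: 6 methyl 4-methoxy-3-(3-methylbut-2-en-1-yl)-5-[(triisopropylsilyl)oxy]benzoate; 7 N-methoxy-N-methylacetamide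
Product: 8 3-Ar-N-methoxy-N-methyl-3-oxopropanamide
Conditions: 7 (2.3 equiv), LiN(iPr)2 (2.3 equiv), THF, −78 °C; then 6, −78 to −10 °C; 1 M HCl
Reagents that add atoms: none
Why: Crossed Claisen condensation of the amide lithium enolate with the aryl ester, where immediate deprotonation of the β-keto amide by the second equivalent of base prevents over-addition.

Step 6
Reactants: 8 3-Ar-N-methoxy-N-methyl-3-oxopropanamide
Product: 9 (3S)-3-Ar-3-hydroxy-N-methoxy-N-methylpropanamide
Conditions: RuCl[(S,S)-TsDPEN](p-cymene) (1 mol %), HCO2H/Et3N (5:2), DMF, 35 °C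
Reagents that add atoms: none
Why: Noyori–Ikariya asymmetric transfer hydrogenation, in which the (S,S) catalyst delivers hydride to one face of the aryl ketone through the CH/π-organised six-membered transition state to give the (S)-benzylic alcohol (same sense as for acetophenone and aryl β-keto amides) without touching the prenyl alkene.

Step 7
Reactants: 9 (3S)-3-Ar-3-hydroxy-N-methoxy-N-methylpropanamide; 10 3-chlorocyclohex-2-en-1-one
Product: 11 (3S)-3-Ar-N-methoxy-N-methyl-3-[(3-oxocyclohex-1-en-1-yl)oxy]propanamide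
Conditions: KN(SiMe3)2 (1.0 equiv), THF, −78 °C; then 10 (1.2 equiv), −78 to −30 °C; pH 7 buffer
Reagents that add atoms: none
Why: Vinylic addition–elimination of the potassium alkoxide on the β-chloroenone gives the vinylogous ester, and because the carbinol C–O bond is never broken the (S) configuration is retained.

Step 8
Reactants: 11 (3S)-3-Ar-N-methoxy-N-methyl-3-[(3-oxocyclohex-1-en-1-yl)oxy]propanamide
Product: 12 (3S)-3-Ar-3-{[3-(tert-butyldimethylsilyloxy)cyclohexa-1,3-dien-1-yl]oxy}-N-methoxy-N-methylpropanamide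
Conditions: tBuMe2SiOTf (1.15 equiv), Et3N (2.5 equiv), CH2Cl2, −78 to 0 °C; pentane, filter; used crude
Reagents that add atoms: tert-butyldimethylsilyl trifluoromethanesulfonate, CC(C)(C)[Si](C)(C)OS(=O)(=O)C(F)(F)F
Why: Soft enolisation (silyl triflate/amine) at the α′-CH2 of the vinylogous ester gives the cross-conjugated 1-alkoxy-3-silyloxy diene, the cyclic counterpart of Danishefsky's diene, without a base strong enough to cause β-elimination next to the amide.

Step 9
Reactants: 12 (3S)-3-Ar-3-{[3-(tert-butyldimethylsilyloxy)cyclohexa-1,3-dien-1-yl]oxy}-N-methoxy-N-methylpropanamide; 13 ethynylmagnesium bromide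
Product: 16 (2S)-2-Ar-7-[(tert-butyldimethylsilyl)oxy]-2,3-dihydro-4H-chromen-4-one, via ynone 14 (not isolated), via tricyclic cycloadduct 15 (not isolated)
Conditions: HC≡CMgBr (3 equiv), THF, −20 to 0 °C; inverse quench into cold aq NH4Cl; crude 14 in toluene (0.01 M), BHT, 80 °C then 150 °C (sealed tube)
Reagents that add atoms: none
Why: Proposed new method: Weinreb ketone synthesis gives terminal ynone 14, whose alkyne is held over the electron-rich diene by the four-atom O1–C2–C3–C4 tether so that an intramolecular normal-demand Diels–Alder reaction (alkyne α-carbon to the alkoxy-bearing diene terminus, β-carbon to the CH terminus, matched by both tether and polarity) closes ring C and a bicyclo[2.2.2]octadiene, which then loses ethene by retro-Diels–Alder reaction (Alder–Rickert) to leave ring A as the 7-silyloxy arene with O1 kept at the former bridgehead; the closest known chemistry is the intermolecular Alder–Rickert synthesis of resorcinol ketones from 1-alkoxy-3-silyloxycyclohexa-1,3-dienes and alkynones together with bridgehead-tethered intramolecular Diels–Alder reactions of 1-substituted cyclohexadienes, and C2 takes no part so it stays (S).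

Step 10
Reactants: 16 (2S)-2-Ar-7-[(tert-butyldimethylsilyl)oxy]-2,3-dihydro-4H-chromen-4-one
Product: 17 erylatissin C, (2S)-7-hydroxy-2-[3-hydroxy-4-methoxy-5-(3-methylbut-2-en-1-yl)phenyl]-2,3-dihydro-4H-chromen-4-one
Conditions: Bu4NF (2.5 equiv), AcOH (2.5 equiv), THF, 0 °C to rt
Reagents that add atoms: none
Why: Fluoride-mediated cleavage of both aryl silyl ethers, buffered with acetic acid so that no phenoxide or enolate opens the flavanone ring (retro-oxa-Michael) and racemises C2.

**Compound list**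

1 | methyl 3-bromo-4-hydroxy-5-methoxybenzoate | COC(=O)c1cc(Br)c(O)c(OC)c1 | starting material
2 | methyl 3-bromo-4,5-dihydroxybenzoate | COC(=O)c1cc(Br)c(O)c(O)c1 | intermediate
3 | methyl 3-bromo-5-hydroxy-4-methoxybenzoate | COC(=O)c1cc(Br)c(OC)c(O)c1 | intermediate
4 | methyl 3-bromo-4-methoxy-5-[(triisopropylsilyl)oxy]benzoate | COC(=O)c1cc(Br)c(OC)c(O[Si](C(C)C)(C(C)C)C(C)C)c1 | intermediate
5 | tributyl(3-methylbut-2-en-1-yl)stannane | CCCC[Sn](CCCC)(CCCC)CC=C(C)C | starting material
6 | methyl 4-methoxy-3-(3-methylbut-2-en-1-yl)-5-[(triisopropylsilyl)oxy]benzoate | COC(=O)c1cc(CC=C(C)C)c(OC)c(O[Si](C(C)C)(C(C)C)C(C)C)c1 | intermediate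
7 | N-methoxy-N-methylacetamide | CC(=O)N(C)OC | starting material
8 | N-methoxy-N-methyl-3-{4-methoxy-3-(3-methylbut-2-en-1-yl)-5-[(triisopropylsilyl)oxy]phenyl}-3-oxopropanamide | CON(C)C(=O)CC(=O)c1cc(CC=C(C)C)c(OC)c(O[Si](C(C)C)(C(C)C)C(C)C)c1 | intermediate
9 | (3S)-3-hydroxy-N-methoxy-N-methyl-3-{4-methoxy-3-(3-methylbut-2-en-1-yl)-5-[(triisopropylsilyl)oxy]phenyl}propanamide | CON(C)C(=O)C[C@H](O)c1cc(CC=C(C)C)c(OC)c(O[Si](C(C)C)(C(C)C)C(C)C)c1 | intermediate
10 | 3-chlorocyclohex-2-en-1-one | O=C1C=C(Cl)CCC1 | starting material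
11 | (3S)-N-methoxy-N-methyl-3-{4-methoxy-3-(3-methylbut-2-en-1-yl)-5-[(triisopropylsilyl)oxy]phenyl}-3-[(3-oxocyclohex-1-en-1-yl)oxy]propanamide | CON(C)C(=O)C[C@H](OC1=CC(=O)CCC1)c1cc(CC=C(C)C)c(OC)c(O[Si](C(C)C)(C(C)C)C(C)C)c1 | intermediate
12 | (3S)-3-{[3-(tert-butyldimethylsilyloxy)cyclohexa-1,3-dien-1-yl]oxy}-N-methoxy-N-methyl-3-{4-methoxy-3-(3-methylbut-2-en-1-yl)-5-[(triisopropylsilyl)oxy]phenyl}propanamide | CON(C)C(=O)C[C@H](OC1=CC(O[Si](C)(C)C(C)(C)C)=CCC1)c1cc(CC=C(C)C)c(OC)c(O[Si](C(C)C)(C(C)C)C(C)C)c1 | intermediate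
13 | ethynylmagnesium bromide | C#C[Mg]Br | starting material
14 | (5S)-5-{[3-(tert-butyldimethylsilyloxy)cyclohexa-1,3-dien-1-yl]oxy}-5-{4-methoxy-3-(3-methylbut-2-en-1-yl)-5-[(triisopropylsilyl)oxy]phenyl}pent-1-yn-3-one | C#CC(=O)C[C@H](OC1=CC(O[Si](C)(C)C(C)(C)C)=CCC1)c1cc(CC=C(C)C)c(OC)c(O[Si](C(C)C)(C(C)C)C(C)C)c1 | intermediate
15 | (3S)-9-[(tert-butyldimethylsilyl)oxy]-3-{4-methoxy-3-(3-methylbut-2-en-1-yl)-5-[(triisopropylsilyl)oxy]phenyl}-2-oxatricyclo[6.2.2.0(1,6)]dodeca-6,9-dien-5-one (both bridgehead epimers; the bridgeheads are lost on ethene extrusion) | O=C1C[C@@H](c4cc(CC=C(C)C)c(OC)c(O[Si](C(C)C)(C(C)C)C(C)C)c4)OC23CCC(C=C12)C(O[Si](C)(C)C(C)(C)C)=C3 | intermediate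
16 | (2S)-7-[(tert-butyldimethylsilyl)oxy]-2-{4-methoxy-3-(3-methylbut-2-en-1-yl)-5-[(triisopropylsilyl)oxy]phenyl}-2,3-dihydro-4H-chromen-4-one | COc1c(O[Si](C(C)C)(C(C)C)C(C)C)cc([C@@H]2CC(=O)c3ccc(O[Si](C)(C)C(C)(C)C)cc3O2)cc1CC=C(C)C | intermediate
17 | erylatissin C, (2S)-7-hydroxy-2-[3-hydroxy-4-methoxy-5-(3-methylbut-2-en-1-yl)phenyl]-2,3-dihydro-4H-chromen-4-one | COc1c(O)cc([C@@H]2CC(=O)c3ccc(O)cc3O2)cc1CC=C(C)C | target

**Step count and risk**

Total steps: 10. Longest linear sequence: 10 (1 → 17; 5, 7, 10 and 13 are bought).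

The three steps most likely to fail:

Step 9 (Grignard, tethered cycloaddition, ethene loss). The free ynone 14 may oligomerise or add the released amine, or the tether may not reach. The fallback separates the two ring closures, sets out from 8 and comes back at 17. Transfer hydrogenation of 8 with the enantiomeric catalyst RuCl[(R,R)-TsDPEN](p-cymene) gives the (3R)-hydroxy amide F1. Excess HC≡CMgBr converts it into the (5R)-β-hydroxy ynone F2. This is heated with 1,3-bis(trimethylsilyloxy)cyclohexa-1,3-diene F3 (from cyclohexane-1,3-dione, Me3SiCl, Et3N, ZnCl2), which silylates the free hydroxyl in situ and then undergoes the classical intermolecular Diels–Alder/Alder–Rickert sequence. Methanolic work-up removes the trimethylsilyl groups and gives the (3R)-1-(2,4-dihydroxyphenyl)-3-hydroxy ketone F4. Mitsunobu cyclisation (PPh3, DIAD) through the 2-OH closes ring C with inversion to the (2S)-7-hydroxy flavanone triisopropylsilyl ether F5. Bu4NF/AcOH then gives 17.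

Step 8 (soft enolisation of 11). The silyl triflate may give the regioisomeric diene or ionise the benzylic C–O bond. The fallback fixes the diene regiochemistry on an achiral building block, sets out from 9 and comes back at 12, bypassing 11. Purchased 3-iodocyclohex-2-en-1-one is silylated (tBuMe2SiOTf, Et3N) to 3-(tert-butyldimethylsilyloxy)-1-iodocyclohexa-1,3-diene F6. Alcohol 9 is then joined to F6 by a copper-catalysed C–O coupling (copper monoiodide CuI, 3,4,7,8-tetramethyl-1,10-phenanthroline, Cs2CO3, toluene, 80 °C), an Ullmann-type vinylation that leaves the carbinol centre untouched.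

Step 7 (alkoxide substitution on 10). The potassium alkoxide of 9 may undergo retro-aldol cleavage, or the product may undergo β-elimination. The fallback avoids any alkoxide, sets out from 8 and comes back at 11. Transfer hydrogenation with RuCl[(R,R)-TsDPEN](p-cymene) gives the (3R)-hydroxy amide F7 (the same compound as F1). Mitsunobu etherification (PPh3, DIAD, THF, 0 °C) with cyclohexane-1,3-dione as the acidic partner O-alkylates the vinylogous acid with inversion and gives (S)-11.

**Further compounds**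

F1 | step 9 | (3R)-3-hydroxy-N-methoxy-N-methyl-3-{4-methoxy-3-(3-methylbut-2-en-1-yl)-5-[(triisopropylsilyl)oxy]phenyl}propanamide | CON(C)C(=O)C[C@@H](O)c1cc(CC=C(C)C)c(OC)c(O[Si](C(C)C)(C(C)C)C(C)C)c1
F2 | step 9 | (5R)-5-hydroxy-5-{4-methoxy-3-(3-methylbut-2-en-1-yl)-5-[(triisopropylsilyl)oxy]phenyl}pent-1-yn-3-one | C#CC(=O)C[C@@H](O)c1cc(CC=C(C)C)c(OC)c(O[Si](C(C)C)(C(C)C)C(C)C)c1
F3 | step 9 | 1,3-bis(trimethylsilyloxy)cyclohexa-1,3-diene | C[Si](C)(C)OC1=CC(O[Si](C)(C)C)=CCC1
F4 | step 9 | (3R)-1-(2,4-dihydroxyphenyl)-3-hydroxy-3-{4-methoxy-3-(3-methylbut-2-en-1-yl)-5-[(triisopropylsilyl)oxy]phenyl}propan-1-one | O=C(C[C@@H](O)c1cc(CC=C(C)C)c(OC)c(O[Si](C(C)C)(C(C)C)C(C)C)c1)c1ccc(O)cc1O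
F5 | step 9 | (2S)-7-hydroxy-2-{4-methoxy-3-(3-methylbut-2-en-1-yl)-5-[(triisopropylsilyl)oxy]phenyl}-2,3-dihydro-4H-chromen-4-one | COc1c(O[Si](C(C)C)(C(C)C)C(C)C)cc([C@@H]2CC(=O)c3ccc(O)cc3O2)cc1CC=C(C)C
F6 | step 8 | 3-(tert-butyldimethylsilyloxy)-1-iodocyclohexa-1,3-diene | IC1=CC(O[Si](C)(C)C(C)(C)C)=CCC1
F7 | step 7 | (3R)-3-hydroxy-N-methoxy-N-methyl-3-{4-methoxy-3-(3-methylbut-2-en-1-yl)-5-[(triisopropylsilyl)oxy]phenyl}propanamide | CON(C)C(=O)C[C@@H](O)c1cc(CC=C(C)C)c(OC)c(O[Si](C(C)C)(C(C)C)C(C)C)c1
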